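The route rests on disconnecting two bonds of ring A, C10–CH3 and C4–C5. C5 lies between the tertiary carbinol C4 and the oxygenated C6 (an aldol pattern) and is bonded to the methyl-bearing quaternary C10, so copper-catalysed asymmetric methyl transfer from Me2Zn to C10 of a C6 enone creates a C5 zinc enolate that closes ring A onto a C4 side-chain ketone in the same flask. The precursor, (S)-6-isopropyl-3-(4-oxopentyl)cyclohex-2-enone, carries C7 already fixed (from (S)-cryptone), so that imperfect ligand control gives separable diastereomers. Epimerisation at C5, syn-selective ketone reduction and olefination to the isoferulate complete the synthesis.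

Key step: step 6

Remark on numbering: eudesmane numbering is used throughout (C4 carbinol carbon, C5 ring-fusion CH, C6 oxygenated carbon, C7 isopropyl-bearing carbon, C10 quaternary carbon; ring A = C1–C5 and C10, ring B = C5–C10); β is the face of the C10 methyl group.
Remark on stereochemistry: the ring closure of step 6 is expected to be cis, because the new C4–C5 bond forms anti to the new axial C10 methyl. The trans ring fusion is therefore installed by a separate epimerisation at C5 (step 7), and the C4 configuration is attributed to zinc chelation, not to the C10 methyl.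
Assumption: the sense of induction in step 1 is taken from the usual shielding model; the other catalyst enantiomer would be used if it proved opposite.

Step 1
Reactants: 1 3-methylbutanal (isovaleraldehyde); 2 but-3-en-2-one (methyl vinyl ketone)
Product: 3 (2S)-5-oxo-2-(propan-2-yl)hexanal
Conditions: (S)-2-(methoxydiphenylmethyl)pyrrolidine (5 mol %), ethyl 3,4-dihydroxybenzoate (20 mol %), neat, 4 °C
Reagents that add atoms: none
Why: Enamine-catalysed asymmetric Michael addition of an aldehyde to an enone, in which the diaryl(methoxy)methyl group screens one face of the E-enamine of 1 so that 2 bonds to the open face, which sets C2 (the later C7) and should give the S aldehyde with the S catalyst.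

Step 2
Reactants: 3 (2S)-5-oxo-2-(propan-2-yl)hexanal
Product: 4 (4S)-4-(propan-2-yl)cyclohex-2-en-1-one ((S)-cryptone)
Conditions: LiOH (0.1 equiv), i-PrOH, 23 °C
Reagents that add atoms: none
Why: Intramolecular aldol condensation (second half of a Robinson annulation) of the methyl ketone enolate onto the aldehyde with loss of water; the stereocentre becomes the γ-carbon of the enone and should not be deprotonated by catalytic hydroxide at room temperature if the reaction is stopped at full conversion.

Step 3
Reactants: 4 (4S)-4-(propan-2-yl)cyclohex-2-en-1-one; 5 2-(3-chloropropyl)-2-methyl-1,3-dioxolane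
Product: 7 (4S)-1-[3-(2-methyl-1,3-dioxolan-2-yl)propyl]-4-(propan-2-yl)cyclohex-2-en-1-ol (both C1 epimers), via Grignard reagent 6 (not isolated)
Conditions: 5, Mg, THF, 50 °C; then 4, THF, −78 → 0 °C; aq NH4Cl
Reagents that add atoms: none
Why: Grignard 1,2-addition of a primary alkylmagnesium chloride to a cyclohexenone carbonyl at low temperature; the new carbinol centre forms as a mixture that is erased in step 4 and the isopropyl-bearing centre is untouched.

Step 4
Reactants: 7 (4S)-1-[3-(2-methyl-1,3-dioxolan-2-yl)propyl]-4-(propan-2-yl)cyclohex-2-en-1-ol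
Product: 8 (6S)-3-[3-(2-methyl-1,3-dioxolan-2-yl)propyl]-6-(propan-2-yl)cyclohex-2-en-1-one
Conditions: pyridinium chlorochromate [C5H5NH][CrO3Cl] (2 equiv), 4 Å molecular sieves, CH2Cl2, 23 °C
Reagents that add atoms: pyridinium chlorochromate, [O-][Cr](=O)(=O)Cl.c1cc[nH+]cc1
Why: Babler–Dauben oxidative transposition, in which the chromate ester of the tertiary allylic alcohol undergoes a [3,3] shift and the secondary allylic chromate is oxidised to the 3-substituted enone, placing the carbonyl next to the isopropyl-bearing carbon without breaking a bond to that stereocentre; the dioxolane should survive, and any partial loss only anticipates step 5.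

Step 5
Reactants: 8 (6S)-3-[3-(2-methyl-1,3-dioxolan-2-yl)propyl]-6-(propan-2-yl)cyclohex-2-en-1-one
Product: 9 (6S)-3-(4-oxopentyl)-6-(propan-2-yl)cyclohex-2-en-1-one
Conditions: 1 M aq HCl, THF, 0 → 23 °C, about 1 h
Reagents that add atoms: water, O
Why: Acid-catalysed hydrolysis of a dioxolane ketal, kept brief and cold so that the enolisable C7 centre next to the enone carbonyl should stay intact.

Step 6
Reactants: 9 (6S)-3-(4-oxopentyl)-6-(propan-2-yl)cyclohex-2-en-1-one; 10 dimethylzinc
Product: 12 (2S,4aR,8S,8aS)-8-hydroxy-4a,8-dimethyl-2-(propan-2-yl)octahydronaphthalen-1(2H)-one [(4S,5S,7S,10R)-4-hydroxyeudesman-6-one; cis-fused 5β-H ketol], via zinc enolate 11 (not isolated)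
Conditions: Cu(OTf)2 (5 mol %), chiral sulfonate-bearing imidazolinium salt (NHC precursor, 6 mol %; enantiomer that sends CH3 to the Si face of C10), Me2Zn (3 equiv), toluene, −30 → 22 °C; aq NH4Cl
Reagents that add atoms: dimethylzinc (compound 10), C[Zn]C
Why: Proposed new method: a methylcopper species formed from Me2Zn and the NHC–copper catalyst adds CH3 to C10 of the enone, and the resulting methylzinc C5–C6 enolate 11 attacks the zinc-bound side-chain ketone at C4, so that C10–CH3 and C4–C5 form in one flask and ring A closes by a 6-(enolexo)-exo-trig aldol addition. The closest known reactions are the copper-catalysed enantioselective dialkylzinc addition to 3-alkylcyclohex-2-enones that creates quaternary carbons and the copper-catalysed dialkylzinc conjugate addition with aldol cyclisation of acyclic enones onto tethered ketones; their combination on a 3,6-disubstituted cyclohexenone is the untested part. C10 (R) is set by the ligand, which must deliver CH3 to the Si face of C10 (the face cis to the C7 isopropyl group), and the (S)-C7 centre, pseudo-equatorial in the enone half-chair, reinforces this through axial attack, so wrong-face addition would give a separable diastereomer and not the enantiomer. C5 is set by the stereoelectronic demand for axial bond formation on the half-chair enolate anti to the new axial methyl, which makes the kinetic ring fusion cis (5β-H) and calls for the epimerisation of step 7. C4 (S) is set by the zinc bridge between the enolate oxygen and the ketone oxygen in a closed transition state, which holds the C4 oxygen syn to O6 and leaves the C4 methyl as the group that points under ring B. The step needs chemoselective methyl transfer to the enone in the presence of the methyl ketone, which the inertness of Me2Zn towards ketones secures.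

Step 7
Reactants: 12 (2S,4aR,8S,8aS)-8-hydroxy-4a,8-dimethyl-2-(propan-2-yl)octahydronaphthalen-1(2H)-one
Product: 13 (2S,4aR,8S,8aR)-8-hydroxy-4a,8-dimethyl-2-(propan-2-yl)octahydronaphthalen-1(2H)-one [4β-hydroxy-5α-eudesman-6-one; trans-fused]
Conditions: DBU (1 equiv), toluene, 23 → 50 °C, stopped when 12 is consumed
Reagents that add atoms: none
Why: Base-mediated epimerisation α to a ketone through the C5–C6 enolate under thermodynamic control: 13 has the C4 methyl equatorial and the axial 4β-hydroxyl hydrogen-bonded to the C6 carbonyl, whereas 12 must place either the C4 methyl under ring B or the isopropyl group axial; C5–H is acidified by the β-oxygen, and an amidine in an aprotic solvent should leave the more hindered C7–H alone and avoid retro-aldol opening and loss of water.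

Step 8
Reactants: 13 (2S,4aR,8S,8aR)-8-hydroxy-4a,8-dimethyl-2-(propan-2-yl)octahydronaphthalen-1(2H)-one
Product: 14 (1R,2S,4aR,8S,8aS)-4a,8-dimethyl-2-(propan-2-yl)decahydronaphthalene-1,8-diol [5α-eudesmane-4β,6β-diol]
Conditions: Et2BOMe (1.2 equiv), THF/MeOH (4:1), −78 °C; NaBH4, −78 → −20 °C; MeOH co-evaporation
Reagents that add atoms: none
Why: Narasaka–Prasad reduction of a β-hydroxy ketone: the diethylboron chelate between the 4β-oxygen and the C6 carbonyl oxygen sits on the β face, which the axial C10 methyl also screens, so external borohydride adds to the α face of C6 and gives the 6β (axial) alcohol, the syn-1,3-diol.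

Step 9
Reactants: 14 (1R,2S,4aR,8S,8aS)-4a,8-dimethyl-2-(propan-2-yl)decahydronaphthalene-1,8-diol; 15 2-(diethoxyphosphoryl)acetic acid
Product: 16 (1R,2S,4aR,8S,8aS)-8-hydroxy-4a,8-dimethyl-2-(propan-2-yl)decahydronaphthalen-1-yl 2-(diethoxyphosphoryl)acetate
Conditions: 15 (1.5 equiv), DCC, DMAP (0.1 equiv), CH2Cl2, 0 → 23 °C
Reagents that add atoms: none
Why: Steglich esterification in which carbodiimide activation of the phosphonoacetic acid gives a small, ketene-like acyl donor that should acylate the hindered secondary 6β-hydroxyl, while the tertiary 4β-hydroxyl is too hindered to compete.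

Step 10
Reactants: 16 (1R,2S,4aR,8S,8aS)-8-hydroxy-4a,8-dimethyl-2-(propan-2-yl)decahydronaphthalen-1-yl 2-(diethoxyphosphoryl)acetate; 17 3-hydroxy-4-methoxybenzaldehyde (isovanillin)
Product: 18 (1R,2S,4aR,8S,8aS)-8-hydroxy-4a,8-dimethyl-2-(propan-2-yl)decahydronaphthalen-1-yl (2E)-3-(3-hydroxy-4-methoxyphenyl)prop-2-enoate [4β-hydroxy-5α-eudesman-6β-yl (E)-isoferulate; the target]
Conditions: 17 (1.2 equiv), LiCl (3 equiv), DBU (2.5 equiv), MeCN, 0 → 23 °C
Reagents that add atoms: none
Why: Horner–Wadsworth–Emmons olefination under Masamune–Roush conditions, in which the lithium-chelated phosphonate anion adds to the aryl aldehyde and elimination of diethyl phosphate gives the E-cinnamate, the extra DBU covering the free phenol and the mild base sparing the ester and the tertiary alcohol.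

Compound list
1 | 3-methylbutanal (isovaleraldehyde) | CC(C)CC=O | starting material
2 | but-3-en-2-one (methyl vinyl ketone) | CC(=O)C=C | starting material
3 | (2S)-5-oxo-2-(propan-2-yl)hexanal | O=C[C@@H](CCC(C)=O)C(C)C | intermediate
4 | (4S)-4-(propan-2-yl)cyclohex-2-en-1-one ((S)-cryptone) | O=C1C=C[C@H](C(C)C)CC1 | intermediate
5 | 2-(3-chloropropyl)-2-methyl-1,3-dioxolane | CC1(CCCCl)OCCO1 | starting material
6 | [3-(2-methyl-1,3-dioxolan-2-yl)propyl]magnesium chloride (formed in the flask) | CC1(CCC[Mg]Cl)OCCO1 | intermediate
7 | (4S)-1-[3-(2-methyl-1,3-dioxolan-2-yl)propyl]-4-(propan-2-yl)cyclohex-2-en-1-ol (both C1 epimers) | OC1(CCCC2(C)OCCO2)C=C[C@H](C(C)C)CC1 | intermediate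
8 | (6S)-3-[3-(2-methyl-1,3-dioxolan-2-yl)propyl]-6-(propan-2-yl)cyclohex-2-en-1-one | O=C1C=C(CCCC2(C)OCCO2)CC[C@H]1C(C)C | intermediate
9 | (6S)-3-(4-oxopentyl)-6-(propan-2-yl)cyclohex-2-en-1-one (precursor of the key step) | O=C1C=C(CCCC(C)=O)CC[C@H]1C(C)C | intermediate
10 | dimethylzinc | C[Zn]C | starting material
11 | methylzinc C5–C6 enolate of (3R,6S)-3-methyl-3-(4-oxopentyl)-6-(propan-2-yl)cyclohexan-1-one (formed in the flask) | C[Zn]OC1=C[C@](C)(CCCC(C)=O)CC[C@H]1C(C)C | intermediate
12 | (2S,4aR,8S,8aS)-8-hydroxy-4a,8-dimethyl-2-(propan-2-yl)octahydronaphthalen-1(2H)-one (cis-fused ketol, 5β-H) | O=C1[C@H]2[C@](C)(CCC[C@]2(C)O)CC[C@H]1C(C)C | intermediate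
13 | (2S,4aR,8S,8aR)-8-hydroxy-4a,8-dimethyl-2-(propan-2-yl)octahydronaphthalen-1(2H)-one (4β-hydroxy-5α-eudesman-6-one) | O=C1[C@@H]2[C@](C)(CCC[C@]2(C)O)CC[C@H]1C(C)C | intermediate
14 | (1R,2S,4aR,8S,8aS)-4a,8-dimethyl-2-(propan-2-yl)decahydronaphthalene-1,8-diol (5α-eudesmane-4β,6β-diol) | O[C@H]1[C@@H]2[C@](C)(CCC[C@]2(C)O)CC[C@H]1C(C)C | intermediate
15 | 2-(diethoxyphosphoryl)acetic acid | CCOP(=O)(OCC)CC(=O)O | starting material
16 | (1R,2S,4aR,8S,8aS)-8-hydroxy-4a,8-dimethyl-2-(propan-2-yl)decahydronaphthalen-1-yl 2-(diethoxyphosphoryl)acetate | CCOP(=O)(OCC)CC(=O)O[C@H]1[C@@H]2[C@](C)(CCC[C@]2(C)O)CC[C@H]1C(C)C | intermediate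
17 | 3-hydroxy-4-methoxybenzaldehyde (isovanillin) | COc1ccc(C=O)cc1O | starting material
18 | (1R,2S,4aR,8S,8aS)-8-hydroxy-4a,8-dimethyl-2-(propan-2-yl)decahydronaphthalen-1-yl (2E)-3-(3-hydroxy-4-methoxyphenyl)prop-2-enoate | COc1ccc(/C=C/C(=O)O[C@H]2[C@@H]3[C@](C)(CCC[C@]3(C)O)CC[C@H]2C(C)C)cc1O | target

Total step count: 10. Longest linear sequence: 10 steps (1 and 2 to 18).

Steps most likely to fail

Step 6 (the labelled step). What may go wrong: slow methyl transfer from Me2Zn to the trisubstituted enone, protonation of the zinc enolate without ring closure, incomplete facial control at C10, or closure without zinc chelation that inverts C4. The fallback uses known chemistry in separate operations; it sets out from 8 and comes back to the route at 13. Enone ketal 8 would be methylated by the established copper-catalysed asymmetric conjugate addition of Me3Al to 3-alkylcyclohex-2-enones (copper thiophene-2-carboxylate Cu(O2CC4H3S), chiral phosphoramidite, Et2O, −30 °C, protic work-up) to give (3R,6S)-3-methyl-3-[3-(2-methyl-1,3-dioxolan-2-yl)propyl]-6-(propan-2-yl)cyclohexan-1-one F1. Hydrolysis of the dioxolane (1 M aq HCl, THF) would give the diketone (3R,6S)-3-methyl-3-(4-oxopentyl)-6-(propan-2-yl)cyclohexan-1-one F2. Base-mediated intramolecular aldol addition under equilibrating conditions (catalytic NaOMe, MeOH, 23 °C) should then close ring A and settle C4 and C5 to give 13, any C7 epimer being removed by chromatography.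

Step 7. What may go wrong: slow proton transfer at the hindered C5, competing epimerisation at C7, retro-aldol opening, or loss of water to the conjugated enone. The fallback replaces the selective proton transfer by full thermodynamic equilibration with recycling; it sets out from 12 and comes back at 13. Catalytic NaOMe in MeOH at 23 °C would equilibrate C4 and C5 through reversible retro-aldol and aldol closure and both α-carbons through their enolates, which also repairs a wrong C4 configuration. Ketone 13 would be separated from its C7 epimer (2R,4aR,8S,8aR)-8-hydroxy-4a,8-dimethyl-2-(propan-2-yl)octahydronaphthalen-1(2H)-one F3, and F3 returned to the same conditions.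

Step 9. What may go wrong: slow acylation of the axial 6β-hydroxyl, which is flanked by the isopropyl group and lies syn to the C10 methyl and the 4β-hydroxyl. The fallback uses a smaller and more reactive acyl donor and builds the phosphonate afterwards; it sets out from 14 and comes back at 16. Bromoacetyl bromide and pyridine in CH2Cl2 at −20 °C would give (1R,2S,4aR,8S,8aS)-8-hydroxy-4a,8-dimethyl-2-(propan-2-yl)decahydronaphthalen-1-yl 2-bromoacetate F4, and a Michaelis–Arbuzov reaction with P(OEt)3 (neat, 110 °C) would convert F4 into 16.

Further compounds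
F1 | step 6 | (3R,6S)-3-methyl-3-[3-(2-methyl-1,3-dioxolan-2-yl)propyl]-6-(propan-2-yl)cyclohexan-1-one | O=C1C[C@](C)(CCCC2(C)OCCO2)CC[C@H]1C(C)C
F2 | step 6 | (3R,6S)-3-methyl-3-(4-oxopentyl)-6-(propan-2-yl)cyclohexan-1-one | O=C1C[C@](C)(CCCC(C)=O)CC[C@H]1C(C)C
F3 | step 7 | (2R,4aR,8S,8aR)-8-hydroxy-4a,8-dimethyl-2-(propan-2-yl)octahydronaphthalen-1(2H)-one | O=C1[C@@H]2[C@](C)(CCC[C@]2(C)O)CC[C@@H]1C(C)C
F4 | step 9 | (1R,2S,4aR,8S,8aS)-8-hydroxy-4a,8-dimethyl-2-(propan-2-yl)decahydronaphthalen-1-yl 2-bromoacetate | BrCC(=O)O[C@H]1[C@@H]2[C@](C)(CCC[C@]2(C)O)CC[C@H]1C(C)C
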